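**Retrosynthetic overview** (flavanone numbering: O1, C2, C3, C4, C4a, C5–C8, C8a)
1. Enabling feature: ring A (C4a, C5, C6, C7, C8, C8a) is a phloroglucinol with oxygen on C5, C7 and C8a and the C4 ketone on C4a, and O1–C8a=C4a–C4=O in ring C is a vinylogous ester. C2–C3–C4–C4a–C8a–C8–C7–C6–C5 is therefore one unbranched poly-β-carbonyl chain (carbonyls at C4, C8a, C7, C5; carbinol at C2; prenyl groups on the methines C6 and C8).
2. Key disconnections, both in one operation: O1–C8a (C2 hydroxyl onto the C8a ketone with loss of water, closing ring C) and C4a–C5 (acylketene from a tert-butyl ester, closing and aromatising ring A). These lead back to an open-chain tert-butyl 9-silyloxy-3,5,7-trioxononanoate.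
3. The chain is cut at C4–C4a: trianion of a doubly prenylated 3,5-diketo ester plus a β-silyloxy Weinreb amide. The diketo ester comes from tert-butyl acetoacetate, two prenyl bromides and one acetyl unit.
4. The Weinreb amide comes from 4'-hydroxyacetophenone; C2 (S) is set by Noyori transfer hydrogenation of an aryl β-keto ester.
5. Ring order: pyran ring of the chromene (step 2), then ring C, then ring A (both in step 10).

Key step: step 10

Remarks on the chemistry:
- The prenylated methine carbons flanked by carbonyl groups in the chain intermediates epimerise freely and end as sp2 carbons of ring A. These compounds are handled as mixtures of epimers and enol tautomers and are drawn without configuration at those carbons.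
- The (S,S)-TsDPEN catalyst is assumed to give the (S)-carbinol from the aryl β-keto ester, as it does from simple aryl alkyl ketones; if the opposite sense were found, the (R,R)-catalyst would be used.

**Step 1**
Reactants: 1 4'-hydroxyacetophenone; 2 3-chloro-3-methylbut-1-yne
Product: 3 1-{4-[(2-methylbut-3-yn-2-yl)oxy]phenyl}ethan-1-one
Conditions: DBU, CuCl2·2H2O (catalytic), MeCN, 0 °C to rt
Reagents that add atoms: none
Why: Copper-catalysed propargylic substitution of the tertiary chloride by the phenoxide should give the hindered aryl 1,1-dimethylpropargyl ether without touching the ketone.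

**Step 2**
Reactants: 3 1-{4-[(2-methylbut-3-yn-2-yl)oxy]phenyl}ethan-1-one
Product: 4 1-(2,2-dimethyl-2H-chromen-6-yl)ethan-1-one
Conditions: PhNEt2, 190 °C
Reagents that add atoms: none
Why: Aromatic propargyl Claisen rearrangement to either of the two equivalent ortho carbons, followed by 1,5-hydrogen shift and oxa-6π-electrocyclisation, should deliver the 2,2-dimethyl-2H-chromene in one thermal operation.

**Step 3**
Reactants: 4 1-(2,2-dimethyl-2H-chromen-6-yl)ethan-1-one; 5 dimethyl carbonate
Product: 6 methyl 3-(2,2-dimethyl-2H-chromen-6-yl)-3-oxopropanoate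
Conditions: NaH, THF, reflux; then aq HCl
Reagents that add atoms: none
Why: Crossed Claisen condensation of the methyl ketone enolate with dimethyl carbonate is driven by formation of the β-keto ester enolate, and the chromene is inert to NaH.

**Step 4**
Reactants: 6 methyl 3-(2,2-dimethyl-2H-chromen-6-yl)-3-oxopropanoate
Product: 7 methyl (3S)-3-(2,2-dimethyl-2H-chromen-6-yl)-3-hydroxypropanoate
Conditions: RuCl[(S,S)-TsDPEN](p-cymene) (1 mol%), HCO2H/Et3N (5:2), 30 °C
Reagents that add atoms: none
Why: Noyori asymmetric transfer hydrogenation, in which the (S,S)-ligand should direct hydride to the ketone face that gives the (S)-carbinol as for aryl alkyl ketones, while the ester and the chromene alkene are not reduced.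

**Step 5**
Reactants: 7 methyl (3S)-3-(2,2-dimethyl-2H-chromen-6-yl)-3-hydroxypropanoate
Product: 8 (3S)-3-(2,2-dimethyl-2H-chromen-6-yl)-3-hydroxy-N-methoxy-N-methylpropanamide
Conditions: MeNH(OMe)·HCl, iPrMgCl, THF, −20 to 0 °C
Reagents that add atoms: N,O-dimethylhydroxylamine hydrochloride, CNOC.Cl
Why: Weinreb amide formation by aminolysis of the methyl ester with the chloromagnesium amide should proceed on the magnesium alkoxide at low temperature without retro-aldol cleavage or loss of configuration.

**Step 6**
Reactants: 8 (3S)-3-(2,2-dimethyl-2H-chromen-6-yl)-3-hydroxy-N-methoxy-N-methylpropanamide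
Product: 9 (3S)-3-[(tert-butyldimethylsilyl)oxy]-3-(2,2-dimethyl-2H-chromen-6-yl)-N-methoxy-N-methylpropanamide
Conditions: TBSCl, imidazole, DMF, rt
Reagents that add atoms: tert-butyldimethylsilyl chloride, CC(C)(C)[Si](C)(C)Cl
Why: Standard silylation of the secondary benzylic alcohol, whose silyl ether keeps the C2 oxygen from closing ring C before step 10.

**Step 7**
Reactants: 10 tert-butyl 3-oxobutanoate (tert-butyl acetoacetate); 11 1-bromo-3-methylbut-2-ene (prenyl bromide, two equivalents)
Product: 13 tert-butyl 7-methyl-2-(3-methylbut-2-en-1-yl)-3-oxooct-6-enoate, via tert-butyl 7-methyl-3-oxooct-6-enoate enolate 12 (not isolated)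
Conditions: NaH, THF, 0 °C; n-BuLi, 0 °C; 11 (1 equiv), 0 °C; then 11 (1.1 equiv), rt to 45 °C
Reagents that add atoms: none
Why: The acetoacetate dianion alkylates at its more basic γ-carbon and the remaining β-keto ester enolate then takes the second prenyl bromide at the α-carbon, so sequential enolate alkylation places the prenyl groups on the future C8 and C6.

**Step 8**
Reactants: 13 tert-butyl 7-methyl-2-(3-methylbut-2-en-1-yl)-3-oxooct-6-enoate; 14 N-methoxy-N-methylacetamide
Product: 15 tert-butyl 2,4-bis(3-methylbut-2-en-1-yl)-3,5-dioxohexanoate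
Conditions: LiN(iPr)2 (2.2 equiv), THF, −78 to 0 °C; 14, −78 to 0 °C; aq NH4Cl
Reagents that add atoms: none
Why: γ-Acylation of the β-keto ester dianion by the Weinreb amide stops at the chelated tetrahedral adduct, which should release the more acidic 3,5-diketo ester only on work-up.

**Step 9**
Reactants: 15 tert-butyl 2,4-bis(3-methylbut-2-en-1-yl)-3,5-dioxohexanoate; 9 (3S)-3-[(tert-butyldimethylsilyl)oxy]-3-(2,2-dimethyl-2H-chromen-6-yl)-N-methoxy-N-methylpropanamide
Product: 16 tert-butyl (9S)-9-[(tert-butyldimethylsilyl)oxy]-9-(2,2-dimethyl-2H-chromen-6-yl)-2,4-bis(3-methylbut-2-en-1-yl)-3,5,7-trioxononanoate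
Conditions: LiN(iPr)2 (3.5 equiv), THF, −78 to 0 °C; 9, −78 to −20 °C; cold aq NH4Cl
Reagents that add atoms: none
Why: The terminal methyl carbanion of the trianion is its most basic and least hindered site and its acylation by the Weinreb amide again stops at the tetrahedral adduct, so this polyanion acylation should give the tetracarbonyl chain only on buffered work-up with the silyloxy stereocentre untouched.

**Step 10**
Reactants: 16 tert-butyl (9S)-9-[(tert-butyldimethylsilyl)oxy]-9-(2,2-dimethyl-2H-chromen-6-yl)-2,4-bis(3-methylbut-2-en-1-yl)-3,5,7-trioxononanoate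
Product: 21 (2S)-2-(2,2-dimethyl-2H-chromen-6-yl)-5,7-dihydroxy-6,8-bis(3-methylbut-2-en-1-yl)-2,3-dihydro-4H-chromen-4-one, via hydroxy trioxo ester 17 (not isolated), via dihydropyranone ester 18 (not isolated), via acylketene 19 (not isolated), via cyclohexadienone tautomer 20 (not isolated)
Conditions: HF·pyridine, pyridine, THF, 0 °C to rt; TMSOMe, concentrate from PhMe; PhMe (0.005 M), 110 °C, N2 sweep
Reagents that add atoms: none
Why: Proposed new method: HF·pyridine frees the C2 hydroxyl of 17, which adds 6-exo-trig to the C8a carbonyl of the β-diketone and loses water to give dihydropyranone 18 (O1–C8a bond, ring C), the known acid-mediated cyclodehydration of δ-hydroxy-β-diketones, complete below the temperature at which the ester reacts. At 110 °C the β-keto tert-butyl ester loses tert-butanol to acylketene 19, whose C7 enol form is a dienylketene (C5=C6–C7=C8–C8a=C4a) that closes ring A by 6π-electrocyclisation at C4a–C5 (equivalent to a six-membered intramolecular C-acylation of the vinylogous ester) and tautomerises through 20 to the phloroglucinol. The closest known reaction types are the thermal generation of acylketenes from tert-butyl β-keto esters and dioxinones, the base-mediated Claisen folding of 3,5,7-triketo esters and of 4-pyranone keto esters into acylphloroglucinols and 5,7-dihydroxychromones, and the dienylketene electrocyclisation of benzannulations; what is new is their union on a dihydropyranone under neutral conditions. No stereocentre is formed, since C2 comes from step 4, none of its bonds is broken, and the absence of base avoids ring opening by β-elimination. The step needs ring C to close before ring A and C- rather than O-acylation of the ketene; temperature staging secures the first, and the second follows because the C8a oxygen is already the ring ether, so the usual 2-pyranone closure is impossible and C4a is the only nucleophilic atom within six-membered reach of C5. Both prenyl groups and both phenols arise in place from the chain, so ring A needs neither a regiochemical choice nor a protecting group.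

**Compound list**
1 | 4'-hydroxyacetophenone | CC(=O)c1ccc(O)cc1 | starting material
2 | 3-chloro-3-methylbut-1-yne | CC(C)(Cl)C#C | starting material
3 | 1-{4-[(2-methylbut-3-yn-2-yl)oxy]phenyl}ethan-1-one | CC(=O)c1ccc(OC(C)(C)C#C)cc1 | intermediate
4 | 1-(2,2-dimethyl-2H-chromen-6-yl)ethan-1-one | CC(=O)c1ccc2c(c1)C=CC(C)(C)O2 | intermediate
5 | dimethyl carbonate | COC(=O)OC | starting material
6 | methyl 3-(2,2-dimethyl-2H-chromen-6-yl)-3-oxopropanoate | COC(=O)CC(=O)c1ccc2c(c1)C=CC(C)(C)O2 | intermediate
7 | methyl (3S)-3-(2,2-dimethyl-2H-chromen-6-yl)-3-hydroxypropanoate | COC(=O)C[C@@H](c1ccc2c(c1)C=CC(C)(C)O2)O | intermediate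
8 | (3S)-3-(2,2-dimethyl-2H-chromen-6-yl)-3-hydroxy-N-methoxy-N-methylpropanamide | CON(C)C(=O)C[C@@H](c1ccc2c(c1)C=CC(C)(C)O2)O | intermediate
9 | (3S)-3-[(tert-butyldimethylsilyl)oxy]-3-(2,2-dimethyl-2H-chromen-6-yl)-N-methoxy-N-methylpropanamide | CON(C)C(=O)C[C@@H](c1ccc2c(c1)C=CC(C)(C)O2)O[Si](C)(C)C(C)(C)C | intermediate
10 | tert-butyl 3-oxobutanoate (tert-butyl acetoacetate) | CC(=O)CC(=O)OC(C)(C)C | starting material
11 | 1-bromo-3-methylbut-2-ene (prenyl bromide) | CC(C)=CCBr | starting material
12 | tert-butyl 7-methyl-3-oxooct-6-enoate (formed as its enolate, not isolated) | CC(C)=CCCC(=O)CC(=O)OC(C)(C)C | intermediate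
13 | tert-butyl 7-methyl-2-(3-methylbut-2-en-1-yl)-3-oxooct-6-enoate (racemic) | CC(C)=CCCC(=O)C(CC=C(C)C)C(=O)OC(C)(C)C | intermediate
14 | N-methoxy-N-methylacetamide | CC(=O)N(C)OC | starting material
15 | tert-butyl 2,4-bis(3-methylbut-2-en-1-yl)-3,5-dioxohexanoate (epimer and enol mixture) | CC(=O)C(CC=C(C)C)C(=O)C(CC=C(C)C)C(=O)OC(C)(C)C | intermediate
16 | tert-butyl (9S)-9-[(tert-butyldimethylsilyl)oxy]-9-(2,2-dimethyl-2H-chromen-6-yl)-2,4-bis(3-methylbut-2-en-1-yl)-3,5,7-trioxononanoate (epimer and enol mixture at C2 and C4) | CC(C)=CCC(C(=O)OC(C)(C)C)C(=O)C(CC=C(C)C)C(=O)CC(=O)C[C@@H](c1ccc2c(c1)C=CC(C)(C)O2)O[Si](C)(C)C(C)(C)C | intermediate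
17 | tert-butyl (9S)-9-(2,2-dimethyl-2H-chromen-6-yl)-9-hydroxy-2,4-bis(3-methylbut-2-en-1-yl)-3,5,7-trioxononanoate (not isolated) | CC(C)=CCC(C(=O)OC(C)(C)C)C(=O)C(CC=C(C)C)C(=O)CC(=O)C[C@@H](c1ccc2c(c1)C=CC(C)(C)O2)O | intermediate
18 | tert-butyl 4-[(2S)-2-(2,2-dimethyl-2H-chromen-6-yl)-4-oxo-3,4-dihydro-2H-pyran-6-yl]-7-methyl-2-(3-methylbut-2-en-1-yl)-3-oxooct-6-enoate (not isolated) | CC(C)=CCC(C(=O)OC(C)(C)C)C(=O)C(CC=C(C)C)C1=CC(=O)C[C@@H](c2ccc3c(c2)C=CC(C)(C)O3)O1 | intermediate
19 | 4-[(2S)-2-(2,2-dimethyl-2H-chromen-6-yl)-4-oxo-3,4-dihydro-2H-pyran-6-yl]-7-methyl-2-(3-methylbut-2-en-1-yl)octa-1,6-diene-1,3-dione (acylketene, not isolated) | O=C=C(CC=C(C)C)C(=O)C(CC=C(C)C)C1=CC(=O)C[C@@H](c2ccc3c(c2)C=CC(C)(C)O3)O1 | intermediate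
20 | (2S)-2-(2,2-dimethyl-2H-chromen-6-yl)-7-hydroxy-6,8-bis(3-methylbut-2-en-1-yl)-2,3-dihydro-4H-chromene-4,5(4aH)-dione (not isolated) | CC(C)=CCC1=C(O)C(CC=C(C)C)=C2O[C@H](c3ccc4c(c3)C=CC(C)(C)O4)CC(=O)C2C1=O | intermediate
21 | (2S)-2-(2,2-dimethyl-2H-chromen-6-yl)-5,7-dihydroxy-6,8-bis(3-methylbut-2-en-1-yl)-2,3-dihydro-4H-chromen-4-one | CC(C)=CCc1c(O)c(CC=C(C)C)c2c(c1O)C(=O)C[C@@H](c1ccc3c(c1)C=CC(C)(C)O3)O2 | target

**Total step count:** 10
**Longest linear sequence:** 8 steps (steps 1–6, 9 and 10)

**Steps most likely to fail**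

Step 10 (Proposed new method). The polycarbonyl chain may fold in another mode before ring C closes (aldol closure from C3 or 4-pyranone formation). Loss of tert-butanol may be slower than de-tert-butylation with decarboxylation. The ketene may be captured intermolecularly by phenolic product. The fallback uncouples the two ring closures and uses only known chemistry. It sets out from 16, which is treated with HF·pyridine alone, and dihydropyranone ester 18 is isolated. Ring A is then closed as a base-mediated Claisen (Dieckmann-type) condensation of the polyketide ester with Mg(OMe)2 in MeOH at 0 °C to rt and a cold AcOH quench, the classical folding of pyranone keto esters into 5,7-dihydroxy benzopyranones. It comes back to the route at 21. The enantiomeric purity of 21 would have to be checked, because base can open ring C reversibly. This fallback makes no compound outside the compound list (F0).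

Step 9. The third deprotonation of the doubly branched diketo ester may be incomplete, and the basic terminal carbanion may instead remove an α-proton of the amide and trigger β-elimination of the silyloxy group. The fallback replaces the acylation by an aldol addition and an oxidation. It sets out from 9, which is reduced with iBu2AlH (THF, −78 °C) to (3S)-3-[(tert-butyldimethylsilyl)oxy]-3-(2,2-dimethyl-2H-chromen-6-yl)propanal F1. The trianion of 15 adds to this aldehyde at −78 °C, faster than any proton transfer, to give tert-butyl (9S)-9-[(tert-butyldimethylsilyl)oxy]-9-(2,2-dimethyl-2H-chromen-6-yl)-7-hydroxy-2,4-bis(3-methylbut-2-en-1-yl)-3,5-dioxononanoate F2. Dess–Martin periodinane (NaHCO3, CH2Cl2, 0 °C) then oxidises the C7 carbinol, and the fallback comes back to the route at 16.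

Step 8. γ-Deprotonation of the α-branched keto ester may be sluggish, and the hindered dianion may be acylated on oxygen or suffer retro-Claisen cleavage on work-up. The fallback again exchanges acylation for aldol addition and oxidation. It sets out from 13, whose dianion (LiN(iPr)2, THF, −78 °C) adds to acetaldehyde to give tert-butyl 5-hydroxy-2,4-bis(3-methylbut-2-en-1-yl)-3-oxohexanoate F3. Dess–Martin periodinane (NaHCO3, CH2Cl2) oxidises the secondary alcohol, and the fallback comes back to the route at 15.

**Further compounds**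
F0 | step 10 | none | none
F1 | step 9 | (3S)-3-[(tert-butyldimethylsilyl)oxy]-3-(2,2-dimethyl-2H-chromen-6-yl)propanal | O=CC[C@@H](c1ccc2c(c1)C=CC(C)(C)O2)O[Si](C)(C)C(C)(C)C
F2 | step 9 | tert-butyl (9S)-9-[(tert-butyldimethylsilyl)oxy]-9-(2,2-dimethyl-2H-chromen-6-yl)-7-hydroxy-2,4-bis(3-methylbut-2-en-1-yl)-3,5-dioxononanoate (epimer mixture at C2, C4 and C7) | CC(C)=CCC(C(=O)OC(C)(C)C)C(=O)C(CC=C(C)C)C(=O)CC(O)C[C@@H](c1ccc2c(c1)C=CC(C)(C)O2)O[Si](C)(C)C(C)(C)C
F3 | step 8 | tert-butyl 5-hydroxy-2,4-bis(3-methylbut-2-en-1-yl)-3-oxohexanoate (diastereomer mixture) | CC(O)C(CC=C(C)C)C(=O)C(CC=C(C)C)C(=O)OC(C)(C)C
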